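**Plan**

1. Retrosynthetic cuts, in order: the acetyl group on O17; the ring bond O–C16 of the 2,5-dihydrofuran; the C1–C2 bond shared by the dihydrofuran and the 14-membered carbocycle (alkene carbon to carbinol carbon); the C14–C1 bond. What remains is the farnesol chain (C2–C13) plus one methylene.
2. Enabling feature: C15 of the dihydrofuran carries two CH2–O arms (ring C16 and acetoxymethyl C17). Tied through one oxygen they form a symmetric 3-alkylidene oxetane, so the tetrasubstituted C1=C15 alkene has no geometry and C1 can serve as an alkenyl bromide.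
3. Forward: farnesol is oxidised at its (E)-terminal methyl, epoxidised at the central alkene, extended by one carbon and joined to 3-(dibromomethylidene)oxetane. The alkenyl bromide then adds to the C2 enal and closes the 14-membered ring.
4. The C2 alkoxide then opens the oxetane at the only CH2 it can reach (the cis arm, C16). Strain release closes the dihydrofuran and frees C17–OH for acetylation.
5. Stereochemistry: both E-alkenes come from (2E,6E)-farnesol; the (7R,8R)-epoxide from a Shi epoxidation of the only electron-rich alkene; C2 (R) from a chiral sulfonamide–chromium reagent in the ring closure.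

Key step: step 10

Remark: cembrane numbers are used for the macrocycles (C1 = alkenyl ring carbon, C2 = O-bearing CH, C3=C4, C7/C8 epoxide, C11=C12, C15 = second alkene carbon of the dihydrofuran, C16 = ring OCH2, C17 = CH2OAc). (2E,6E)-Farnesol, oxetan-3-one and the D-fructose-derived epoxidation ketone are taken as commercial.

**Route**

Step 1
Reactants: 1 (2E,6E)-farnesol
Product: 2 (2E,6E)-farnesyl acetate
Conditions: Ac2O, pyridine, DMAP (cat.), CH2Cl2, 0 °C to rt
Reagents that add atoms: acetic anhydride, CC(=O)OC(C)=O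
Why: DMAP-catalysed acetylation of a primary allylic alcohol; the allylic acetate also lowers the nucleophilicity of the C2=C3 alkene for the later epoxidation.

Step 2
Reactants: 2 (2E,6E)-farnesyl acetate
Product: 3 (2E,6E,10E)-12-hydroxy-3,7,11-trimethyldodeca-2,6,10-trien-1-yl acetate
Conditions: SeO2 (cat.), t-BuOOH, salicylic acid (cat.), CH2Cl2, rt
Reagents that add atoms: tert-butyl hydroperoxide, CC(C)(C)OO (the oxygen atom passes through SeO2)
Why: SeO2 allylic oxidation (ene reaction, then 2,3-sigmatropic shift) should take the (E)-methyl of the terminal, most electron-rich alkene and give the (E)-allylic alcohol.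

Step 3
Reactants: 3 (2E,6E,10E)-12-hydroxy-3,7,11-trimethyldodeca-2,6,10-trien-1-yl acetate
Product: 4 (2E,6E,10E)-3,7,11-trimethyl-12-oxododeca-2,6,10-trien-1-yl acetate
Conditions: MnO2, CH2Cl2, rt
Reagents that add atoms: none
Why: MnO2 oxidation of an allylic alcohol to the enal; conjugation now deactivates the C10=C11 alkene toward electrophilic oxidants.

Step 4
Reactants: 4 (2E,6E,10E)-3,7,11-trimethyl-12-oxododeca-2,6,10-trien-1-yl acetate
Product: 5 (2E,10E)-(6R,7R)-6,7-epoxy-3,7,11-trimethyl-12-oxododeca-2,10-dien-1-yl acetate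
Conditions: 1,2:4,5-di-O-isopropylidene-β-D-erythro-2,3-hexodiulo-2,6-pyranose (0.3 equiv), KHSO5 (as Oxone), K2CO3, Bu4NHSO4, Na2B4O7/Na2EDTA buffer, MeCN/CH2(OMe)2/H2O, 0 °C
Reagents that add atoms: potassium peroxymonosulfate, [K+].[O-]S(=O)(=O)OO
Why: Shi epoxidation; the chiral dioxirane should attack only the central alkene, the other two being deactivated by the enal and the allylic acetate, and the spiro transition state of the D-fructose-derived ketone should give the (6R,7R)-epoxide, while the electron-poor enal should be oxidised far more slowly at 0 °C.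

Step 5
Reactants: 5 (2E,10E)-(6R,7R)-6,7-epoxy-3,7,11-trimethyl-12-oxododeca-2,10-dien-1-yl acetate
Product: 6 (2E,10E)-(6R,7R)-6,7-epoxy-3,7,11-trimethyltrideca-2,10,12-trien-1-yl acetate
Conditions: Ph3PCH3Br, KN(SiMe3)2, THF, 0 °C; then 5, −78 °C to 0 °C
Reagents that add atoms: methyltriphenylphosphonium bromide, C[P+](c1ccccc1)(c1ccccc1)c1ccccc1.[Br-]
Why: Wittig methylenation; the preformed ylide, used in slight deficit to the salt, should take the aldehyde much faster than the acetate and leave the epoxide alone.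

Step 6
Reactants: 7 oxetan-3-one
Product: 8 3-(dibromomethylidene)oxetane
Conditions: CBr4, PPh3, CH2Cl2, 0 °C to rt
Reagents that add atoms: carbon tetrabromide, BrC(Br)(Br)Br
Why: dibromo-olefination (Corey–Fuchs first stage, Wittig type) of a strained, highly electrophilic ketone.

Step 7
Reactants: 6 (2E,10E)-(6R,7R)-6,7-epoxy-3,7,11-trimethyltrideca-2,10,12-trien-1-yl acetate; 8 3-(dibromomethylidene)oxetane
Product: 10 (2E,10E)-(6R,7R)-14-bromo-6,7-epoxy-3,7,11-trimethyl-14-(oxetan-3-ylidene)tetradeca-2,10-dien-1-yl acetate, via B-alkyl-9-BBN borane 9 (not isolated)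
Conditions: 9-BBN-H, THF, 0 °C to rt; then 8 (3 equiv), Pd(dppf)Cl2 (cat.), AsPh3, Cs2CO3, DMF/H2O, rt
Reagents that add atoms: 9-borabicyclo[3.3.1]nonane, [H]B1C2CCCC1CCC2 (its atoms stay only in 9)
Why: 9-BBN should add only to the terminal CH2 of the vinyl group (1,2-hydroboration of the 2-substituted 1,3-diene, giving the homoallylic borane), and the B-alkyl Suzuki–Miyaura coupling with the symmetric gem-dibromide in excess should stop after one C–Br bond because the product bromide is tetrasubstituted; no alkene geometry arises.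

Step 8
Reactants: 10 (2E,10E)-(6R,7R)-14-bromo-6,7-epoxy-3,7,11-trimethyl-14-(oxetan-3-ylidene)tetradeca-2,10-dien-1-yl acetate
Product: 11 (2E,10E)-(6R,7R)-14-bromo-6,7-epoxy-3,7,11-trimethyl-14-(oxetan-3-ylidene)tetradeca-2,10-dien-1-ol
Conditions: K2CO3 (cat.), MeOH, 0 °C to rt
Reagents that add atoms: none
Why: mild transesterification removes the acetate; epoxide, oxetane and alkenyl bromide are inert to carbonate in methanol.

Step 9
Reactants: 11 (2E,10E)-(6R,7R)-14-bromo-6,7-epoxy-3,7,11-trimethyl-14-(oxetan-3-ylidene)tetradeca-2,10-dien-1-ol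
Product: 12 (2E,10E)-(6R,7R)-14-bromo-6,7-epoxy-3,7,11-trimethyl-14-(oxetan-3-ylidene)tetradeca-2,10-dienal
Conditions: MnO2, CH2Cl2, rt
Reagents that add atoms: none
Why: neutral allylic oxidation to the (E)-enal, chosen to keep E/Z isomerisation of the C2=C3 alkene low.

Step 10
Reactants: 12 (2E,10E)-(6R,7R)-14-bromo-6,7-epoxy-3,7,11-trimethyl-14-(oxetan-3-ylidene)tetradeca-2,10-dienal
Product: 13 (2R,3E,7R,8R,11E)-7,8-epoxy-4,8,12-trimethyl-1-(oxetan-3-ylidene)cyclotetradeca-3,11-dien-2-ol
Conditions: CrCl2 (excess), NiCl2 (cat.), N-[2-(4-isopropyl-4,5-dihydro-1,3-oxazol-2-yl)-6-methylphenyl]methanesulfonamide (the antipode that gives 2R), Et3N, THF, rt; 12 added slowly to a final 1 mM; aqueous work-up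
Reagents that add atoms: none
Why: Zerovalent nickel should insert into the C1–Br bond and pass the alkenyl group to trivalent chromium, and the alkenylchromium should add 1,2 to the C2 aldehyde (Nozaki–Hiyama–Kishi reaction run as a macrocyclisation). The closest known reaction type is the Ni/Cr-mediated ring closure of ω-haloalkenyl aldehydes to macrocyclic allylic alcohols under a chiral oxazoline–sulfonamide ligand. The 14-membered carbocycle closes in the exo-trig mode at the carbonyl carbon, and no other ring forms in this step. The new stereocentre C2 is set by the chiral sulfonamide bound to chromium (reagent control), because the C7/C8 epoxide is too remote to bias the aldehyde faces; the ligand antipode that delivers 2R is fixed in a pilot run with each enantiomer. The step needs 1,2- over 1,4-addition and attack on the aldehyde in preference to epoxide and oxetane, which the low basicity and carbonyl selectivity of alkenylchromium secure, and ring closure over oligomerisation, which slow addition at high dilution and the two E-alkenes of the chain support. The C1=C15 alkene cannot lose geometry because C15 carries the symmetric oxetane, whose pinned-back CH2 groups also leave the C1–Br bond open to nickel.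

Step 11
Reactants: 13 (2R,3E,7R,8R,11E)-7,8-epoxy-4,8,12-trimethyl-1-(oxetan-3-ylidene)cyclotetradeca-3,11-dien-2-ol
Product: 14 (2R,7R,8R)-2,16:7,8-diepoxycembra-1(15),3E,11E-trien-17-ol (17-deacetyl-lobophynin B)
Conditions: KH, 18-crown-6, THF, 0 °C to 45 °C; then H2O
Reagents that add atoms: none
Why: Proposed new method: the potassium alkoxide on C2 lies in the alkene plane cis to one oxetane CH2 (C16) and can reach it from the side opposite the oxetane C–O bond (5-exo-tet, nearly collinear), so release of the oxetane ring strain should drive closure of the 2,5-dihydrofuran and expel the C17 alkoxide, while the trans CH2 is out of reach (this differentiates C16 from C17) and attack on the epoxide would need a seven-membered ring spanning an E-alkene; the closest known reaction types are the acid-catalysed intramolecular opening of 3-substituted oxetanes by tethered alcohols to tetrahydrofurans and the alkoxide 5-exo opening of epoxides; C2 is not touched and no new stereocentre forms.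

Step 12
Reactants: 14 (2R,7R,8R)-2,16:7,8-diepoxycembra-1(15),3E,11E-trien-17-ol
Product: 15 lobophynin B
Conditions: Ac2O, pyridine, DMAP (cat.), CH2Cl2, 0 °C
Reagents that add atoms: acetic anhydride, CC(=O)OC(C)=O
Why: acetylation of the only free hydroxyl, a primary allylic alcohol, under buffered basic conditions that the epoxide and the allylic ether tolerate.

**Compound list**

1 | (2E,6E)-farnesol | OC/C=C(C)/CC/C=C(C)/CCC=C(C)C | starting material
2 | (2E,6E)-farnesyl acetate | CC(=O)OC/C=C(C)/CC/C=C(C)/CCC=C(C)C | intermediate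
3 | (2E,6E,10E)-12-hydroxy-3,7,11-trimethyldodeca-2,6,10-trien-1-yl acetate | CC(=O)OC/C=C(C)/CC/C=C(C)/CC/C=C(C)/CO | intermediate
4 | (2E,6E,10E)-3,7,11-trimethyl-12-oxododeca-2,6,10-trien-1-yl acetate | CC(=O)OC/C=C(C)/CC/C=C(C)/CC/C=C(C)/C=O | intermediate
5 | (2E,10E)-(6R,7R)-6,7-epoxy-3,7,11-trimethyl-12-oxododeca-2,10-dien-1-yl acetate | CC(=O)OC/C=C(C)/CC[C@H]1O[C@]1(C)CC/C=C(C)/C=O | intermediate
6 | (2E,10E)-(6R,7R)-6,7-epoxy-3,7,11-trimethyltrideca-2,10,12-trien-1-yl acetate | CC(=O)OC/C=C(C)/CC[C@H]1O[C@]1(C)CC/C=C(C)/C=C | intermediate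
7 | oxetan-3-one | O=C1COC1 | starting material
8 | 3-(dibromomethylidene)oxetane | BrC(Br)=C1COC1 | intermediate
9 | (2E,10E)-(6R,7R)-13-(9-borabicyclo[3.3.1]nonan-9-yl)-6,7-epoxy-3,7,11-trimethyltrideca-2,10-dien-1-yl acetate | CC(=O)OC/C=C(C)/CC[C@H]1O[C@]1(C)CC/C=C(C)/CCB1C2CCCC1CCC2 | intermediate (not isolated)
10 | (2E,10E)-(6R,7R)-14-bromo-6,7-epoxy-3,7,11-trimethyl-14-(oxetan-3-ylidene)tetradeca-2,10-dien-1-yl acetate | CC(=O)OC/C=C(C)/CC[C@H]1O[C@]1(C)CC/C=C(C)/CCC(Br)=C1COC1 | intermediate
11 | (2E,10E)-(6R,7R)-14-bromo-6,7-epoxy-3,7,11-trimethyl-14-(oxetan-3-ylidene)tetradeca-2,10-dien-1-ol | OC/C=C(C)/CC[C@H]1O[C@]1(C)CC/C=C(C)/CCC(Br)=C1COC1 | intermediate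
12 | (2E,10E)-(6R,7R)-14-bromo-6,7-epoxy-3,7,11-trimethyl-14-(oxetan-3-ylidene)tetradeca-2,10-dienal | O=C/C=C(C)/CC[C@H]1O[C@]1(C)CC/C=C(C)/CCC(Br)=C1COC1 | intermediate
13 | (2R,3E,7R,8R,11E)-7,8-epoxy-4,8,12-trimethyl-1-(oxetan-3-ylidene)cyclotetradeca-3,11-dien-2-ol | O[C@@H]1/C=C(C)/CC[C@H]2O[C@]2(C)CC/C=C(C)/CCC1=C3COC3 | intermediate
14 | (2R,7R,8R)-2,16:7,8-diepoxycembra-1(15),3E,11E-trien-17-ol | OCC1=C2CC/C(C)=C/CC[C@@]3(C)O[C@@H]3CC/C(C)=C/[C@H]2OC1 | intermediate
15 | lobophynin B, (2R,7R,8R)-2,16:7,8-diepoxycembra-1(15),3E,11E-trien-17-yl acetate | CC(=O)OCC1=C2CC/C(C)=C/CC[C@@]3(C)O[C@@H]3CC/C(C)=C/[C@H]2OC1 | target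

**Step count and risks**

Total steps: 12. Longest linear sequence: 11 (steps 1–5 and 7–12).

Steps most likely to fail:

1. Step 11 (proposed new method). The unactivated oxetane may resist the alkoxide at temperatures the potassium dienyl alkoxide survives, so that base-induced isomerisation or decomposition precedes ring opening. The fallback sets out from borane 9 and comes back at 14. Borane 9 would be coupled under the step 7 conditions with 1,1-dibromo-2,2-bis[(tert-butyldimethylsilyloxy)methyl]ethene F1 (from commercial 1,3-bis(tert-butyldimethylsilyloxy)propan-2-one, CBr4 and PPh3) to give the bis-silyl alkenyl bromide acetate F2. K2CO3/MeOH would give the alcohol F3 and MnO2 the enal F4. The same Ni/Cr ring closure would give the macrocyclic carbinol F5, and Bu4NF would free the triol F6. Mitsunobu cyclodehydration (PPh3, diisopropyl azodicarboxylate, THF, 0 °C) would then close the dihydrofuran: an oxyphosphonium on the C16 arm is displaced by the C2 hydroxyl (5-exo-tet, C2 retained), one on the C17 arm has no partner and exchanges back. This gives 14.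

2. Step 10 (key step). Facial selectivity at the aldehyde may be poor in the macrocyclic transition state, or the ligand-bound chromium reagent may be too hindered for the tetrasubstituted alkenyl group. The fallback sets out from 12 and comes back at 13. A ligand-free ring closure (CrCl2, NiCl2 cat., DMSO, high dilution) would give 13 together with its (2S)-epimer F7. MnO2 would oxidise the mixture to the cross-conjugated dienone F8. Corey–Bakshi–Shibata reduction (oxazaborolidine antipode chosen for 2R, catecholborane, toluene, −78 °C) would return 13.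

3. Step 7. Transmetalation of the homoallylic borane may be slow, with protodeboronation or a second coupling at the remaining C–Br bond taking over. The fallback sets out from 9 and comes back at 10. Oxidation of 9 (NaBO3·4H2O, THF/H2O) would give the primary alcohol F9. I2, PPh3 and imidazole would give the iodide F10. Zinc insertion (Zn dust, LiCl, THF) would give the alkylzinc iodide F11. Negishi coupling with excess 8 (PdCl2(DPEphos) cat., THF, rt) would give 10.

**Further compounds**

F1 | step 11 | 1,1-dibromo-2,2-bis[(tert-butyldimethylsilyloxy)methyl]ethene | CC(C)(C)[Si](C)(C)OCC(=C(Br)Br)CO[Si](C)(C)C(C)(C)C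
F2 | step 11 | (2E,10E)-(6R,7R)-14-bromo-16-(tert-butyldimethylsilyloxy)-15-[(tert-butyldimethylsilyloxy)methyl]-6,7-epoxy-3,7,11-trimethylhexadeca-2,10,14-trien-1-yl acetate | CC(=O)OC/C=C(C)/CC[C@H]1O[C@]1(C)CC/C=C(C)/CCC(Br)=C(CO[Si](C)(C)C(C)(C)C)CO[Si](C)(C)C(C)(C)C
F3 | step 11 | (2E,10E)-(6R,7R)-14-bromo-16-(tert-butyldimethylsilyloxy)-15-[(tert-butyldimethylsilyloxy)methyl]-6,7-epoxy-3,7,11-trimethylhexadeca-2,10,14-trien-1-ol | OC/C=C(C)/CC[C@H]1O[C@]1(C)CC/C=C(C)/CCC(Br)=C(CO[Si](C)(C)C(C)(C)C)CO[Si](C)(C)C(C)(C)C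
F4 | step 11 | (2E,10E)-(6R,7R)-14-bromo-16-(tert-butyldimethylsilyloxy)-15-[(tert-butyldimethylsilyloxy)methyl]-6,7-epoxy-3,7,11-trimethylhexadeca-2,10,14-trienal | O=C/C=C(C)/CC[C@H]1O[C@]1(C)CC/C=C(C)/CCC(Br)=C(CO[Si](C)(C)C(C)(C)C)CO[Si](C)(C)C(C)(C)C
F5 | step 11 | (2R,3E,7R,8R,11E)-1-[1,3-bis(tert-butyldimethylsilyloxy)propan-2-ylidene]-7,8-epoxy-4,8,12-trimethylcyclotetradeca-3,11-dien-2-ol | O[C@@H]1/C=C(C)/CC[C@H]2O[C@]2(C)CC/C=C(C)/CCC1=C(CO[Si](C)(C)C(C)(C)C)CO[Si](C)(C)C(C)(C)C
F6 | step 11 | (2R,3E,7R,8R,11E)-1-(1,3-dihydroxypropan-2-ylidene)-7,8-epoxy-4,8,12-trimethylcyclotetradeca-3,11-dien-2-ol | O[C@@H]1/C=C(C)/CC[C@H]2O[C@]2(C)CC/C=C(C)/CCC1=C(CO)CO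
F7 | step 10 | (2S,3E,7R,8R,11E)-7,8-epoxy-4,8,12-trimethyl-1-(oxetan-3-ylidene)cyclotetradeca-3,11-dien-2-ol | O[C@H]1/C=C(C)/CC[C@H]2O[C@]2(C)CC/C=C(C)/CCC1=C3COC3
F8 | step 10 | (3E,7R,8R,11E)-7,8-epoxy-4,8,12-trimethyl-1-(oxetan-3-ylidene)cyclotetradeca-3,11-dien-2-one | O=C1/C=C(C)/CC[C@H]2O[C@]2(C)CC/C=C(C)/CCC1=C3COC3
F9 | step 7 | (2E,10E)-(6R,7R)-6,7-epoxy-13-hydroxy-3,7,11-trimethyltrideca-2,10-dien-1-yl acetate | CC(=O)OC/C=C(C)/CC[C@H]1O[C@]1(C)CC/C=C(C)/CCO
F10 | step 7 | (2E,10E)-(6R,7R)-6,7-epoxy-13-iodo-3,7,11-trimethyltrideca-2,10-dien-1-yl acetate | CC(=O)OC/C=C(C)/CC[C@H]1O[C@]1(C)CC/C=C(C)/CCI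
F11 | step 7 | [(3E,11E)-(7R,8R)-13-acetoxy-7,8-epoxy-3,7,11-trimethyltrideca-3,11-dien-1-yl]zinc iodide | CC(=O)OC/C=C(C)/CC[C@H]1O[C@]1(C)CC/C=C(C)/CC[Zn]I
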